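**Plan**
- Retrosynthesis: the two free phenols are masked (4'-O-benzyl, 5-O-methyl), ring C is opened at O1–C2 to a 2-hydroxyaryl 1,3-diketone, and the diketone is cut at both C2–C3 and C2–C1'.
- The cut is possible because C2 of ring C is a carbonyl-level carbon lying between C3 (the acetyl methyl of a ring A acetophenone) and C1' of ring B, so it can be delivered as carbon monoxide between a ketone enolate and an aryl bromide.
- Forward: the ring A ketone and the ring B bromide are made separately and joined through CO into the open-chain diketone; ring C (the pyranone) is then closed by cyclodehydration, and both phenols are released last.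
- Stereochemistry: the target has no stereocentre and no stereogenic double bond, so none has to be set.

Key step: step 4

Remark: "Dihidroxy" is read as dihydroxy and flavone numbering is used (ring A = C5–C8, ring C = O1/C2–C4, ring B = C1'–C6'); metal or boron salts and chelates of numbered compounds that exist before work-up are treated as forms of those compounds.

**Step 1**
Reactants: 1 1,2,3,5-tetramethoxybenzene
Product: 3 2-hydroxy-3,4,6-trimethoxyacetophenone, via 2,3,4,6-tetramethoxyacetophenone 2 (not isolated)
Conditions: AcCl (1.2 equiv), AlCl3 (2.5 equiv), Et2O, 0 °C to rt; then ice/1 M HCl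
Reagents that add atoms: acetyl chloride, CC(Cl)=O
Why: Friedel–Crafts acylation of the very electron-rich arene at C4 (equivalent to C6 by symmetry) gives 2, and AlCl3 bound to its carbonyl then cleaves, under chelation control, the more crowded ortho methyl ether (the 2-OMe wedged between acetyl and 3-OMe), the resulting six-membered aluminium phenoxide chelate shielding the other ortho ether.

**Step 2**
Reactants: 4 2,3-dimethoxyphenol
Product: 5 4-bromo-2,3-dimethoxyphenol
Conditions: NBS (1.0 equiv), MeCN, −20 to 0 °C
Reagents that add atoms: N-bromosuccinimide, O=C1CCC(=O)N1Br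
Why: Electrophilic aromatic bromination with NBS in a polar solvent is para-selective for phenols, and C4 is para to the hydroxyl (the strongest donor) and ortho to the 3-OMe, while low temperature and one equivalent of NBS should hold back attack at C6 and dibromination.

**Step 3**
Reactants: 5 4-bromo-2,3-dimethoxyphenol
Product: 6 1-benzyloxy-4-bromo-2,3-dimethoxybenzene
Conditions: BnBr (1.1 equiv), K2CO3 (1.5 equiv), DMF, rt
Reagents that add atoms: benzyl bromide, BrCc1ccccc1
Why: Williamson ether synthesis, in which the phenoxide formed with K2CO3 is alkylated by benzyl bromide in an SN2 reaction while the aryl bromide and the methyl ethers stay untouched.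

**Step 4**
Reactants: 3 2-hydroxy-3,4,6-trimethoxyacetophenone; 6 1-benzyloxy-4-bromo-2,3-dimethoxybenzene; 7 carbon monoxide
Product: 8 1-(4-benzyloxy-2,3-dimethoxyphenyl)-3-(2-hydroxy-3,4,6-trimethoxyphenyl)propane-1,3-dione
Conditions: 3 (2.0 equiv), NaN(SiMe3)2 (4.0 equiv), THF, 0 °C; then 6 (1.0 equiv), Pd(dba)2 (5 mol %), Ph2P(CH2)3PPh2 (6 mol %), CO (1.5 equiv, sealed vessel), THF, 80 °C; then 1 M HCl
Reagents that add atoms: carbon monoxide (compound 7), [C-]#[O+]
Why: Zerovalent palladium carrying the chelating bisphosphine adds oxidatively to the C–Br bond of 6, CO inserts to give an aroyl complex of divalent palladium (this creates C1'–C2), the carbon terminus of the sodium phenoxide–enolate dianion of 3 replaces bromide on palladium, and reductive elimination forms C2–C3 and regenerates zerovalent palladium. The closest known reaction type is the palladium-catalysed carbonylative α-arylation of aryl methyl ketones with aryl bromides to 1,3-diketones, which is also the opening stage of one-pot carbonylative flavone syntheses from 2-hydroxyacetophenones. No ring is closed and no stereocentre is formed; the step joins the ring A and ring B halves through the CO-derived carbon that becomes C2. The selectivity required is acylation at the methyl carbon instead of the phenoxide oxygen, together with CO insertion ahead of direct α-arylation: the dianion reacts at its more nucleophilic carbon, any aryl ester formed at oxygen would be carried to the same diketone by a base-mediated Baker–Venkataraman O-to-C acyl shift, and the CO atmosphere with the bidentate ligand favours the acyl complex. The second equivalent of dianion deprotonates the product, so the diketone is withdrawn as its chelated sodium enolate and should neither be acylated twice nor suffer retro-Claisen cleavage. The benzyl and methyl ethers are inert to the base and to the catalyst.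

**Step 5**
Reactants: 8 1-(4-benzyloxy-2,3-dimethoxyphenyl)-3-(2-hydroxy-3,4,6-trimethoxyphenyl)propane-1,3-dione
Product: 9 4'-benzyloxy-5,7,8,2',3'-pentamethoxyflavone (2-[4-(benzyloxy)-2,3-dimethoxyphenyl]-5,7,8-trimethoxy-4H-chromen-4-one)
Conditions: H2SO4 (cat.), AcOH, 80 °C
Reagents that add atoms: none
Why: Acid-catalysed cyclodehydration of a 2-hydroxyphenyl 1,3-diketone, in which the only free ring A hydroxyl adds to the carbonyl next to ring B (6-exo-trig, giving the 2-hydroxyflavanone hemiketal) and loss of water gives the aromatic 4-pyranone of ring C, the ethers being expected to survive brief exposure to catalytic acid.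

**Step 6**
Reactants: 9 4'-benzyloxy-5,7,8,2',3'-pentamethoxyflavone
Product: 10 5,4'-dihydroxy-7,8,2',3'-tetramethoxyflavone (5-hydroxy-2-(4-hydroxy-2,3-dimethoxyphenyl)-7,8-dimethoxy-4H-chromen-4-one)
Conditions: BCl3 (1 M in CH2Cl2, 5 equiv), C6HMe5 (3 equiv), CH2Cl2, −78 to 0 °C; then H2O
Reagents that add atoms: none
Why: Lewis acid ether cleavage with BCl3, in which the aryl benzyl ether is cleaved at low temperature while pentamethylbenzene intercepts the benzyl cation by Friedel–Crafts alkylation, and on warming BCl3 chelated between the C4 carbonyl and the peri 5-O-methyl oxygen removes that methyl group selectively, the 7-, 8-, 2'- and 3'-methyl ethers lacking such a carbonyl chelate.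

**Compound list**
1 | 1,2,3,5-tetramethoxybenzene | COc1cc(OC)c(OC)c(OC)c1 | starting material
2 | 2,3,4,6-tetramethoxyacetophenone | CC(=O)c1c(OC)cc(OC)c(OC)c1OC | intermediate (not isolated)
3 | 2-hydroxy-3,4,6-trimethoxyacetophenone | CC(=O)c1c(O)c(OC)c(OC)cc1OC | intermediate
4 | 2,3-dimethoxyphenol | COc1cccc(O)c1OC | starting material
5 | 4-bromo-2,3-dimethoxyphenol | COc1c(O)ccc(Br)c1OC | intermediate
6 | 1-benzyloxy-4-bromo-2,3-dimethoxybenzene | Brc1ccc(OCc2ccccc2)c(OC)c1OC | intermediate
7 | carbon monoxide | [C-]#[O+] | starting material
8 | 1-(4-benzyloxy-2,3-dimethoxyphenyl)-3-(2-hydroxy-3,4,6-trimethoxyphenyl)propane-1,3-dione (drawn as the diketo tautomer) | COc1cc(OC)c(C(=O)CC(=O)c2ccc(OCc3ccccc3)c(OC)c2OC)c(O)c1OC | intermediate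
9 | 4'-benzyloxy-5,7,8,2',3'-pentamethoxyflavone | COc1cc(OC)c2c(=O)cc(-c3ccc(OCc4ccccc4)c(OC)c3OC)oc2c1OC | intermediate
10 | 5,4'-dihydroxy-7,8,2',3'-tetramethoxyflavone | COc1cc(O)c2c(=O)cc(-c3ccc(O)c(OC)c3OC)oc2c1OC | target

**Step count**
Total: 6 steps. Longest linear sequence: 5 steps (4 → 5 → 6 → 8 → 9 → 10); the ring A branch (1 → 3) is one step and joins at step 4.

**Steps most likely to fail**

Step 4. Oxidative addition of the electron-rich, ortho-substituted aryl bromide may be slowed under CO, so that hydrodebromination or carbonyl-free α-arylation competes, and the hindered dianion may be captured too slowly by the acyl complex. The fallback sets out from 6 (with 3) and comes back at 8, replacing the catalytic carbonylation by classical acyl transfer. Bromide 6 would undergo bromine–lithium exchange (n-BuLi, THF, −78 °C) to (4-benzyloxy-2,3-dimethoxyphenyl)lithium F1, which is quenched with CO2 to give 4-benzyloxy-2,3-dimethoxybenzoic acid F2. Esterification of the phenol of 3 with F2 (EDC·HCl, DMAP, CH2Cl2) would give 2-acetyl-3,5,6-trimethoxyphenyl 4-benzyloxy-2,3-dimethoxybenzoate F3. Baker–Venkataraman rearrangement (KOH, pyridine, 50 °C) would then move the aroyl group from oxygen to the methyl carbon and deliver diketone 8.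

Step 2. Bromination may occur in part at C6 (ortho to the hydroxyl and para to the 3-OMe) or twice, since both positions are doubly activated. The fallback sets out from 4 and comes back at 6, using a removable blocking group. Casnati–Skattebøl ortho-formylation (MgCl2, Et3N, paraformaldehyde, MeCN, reflux) should give 2-hydroxy-3,4-dimethoxybenzaldehyde F4, in which the formyl group occupies the competing ortho position. Bromination (Br2, NaOAc, AcOH, rt) can then go only para to the hydroxyl, giving 5-bromo-2-hydroxy-3,4-dimethoxybenzaldehyde F5. Benzylation (BnBr, K2CO3, DMF) would give 2-benzyloxy-5-bromo-3,4-dimethoxybenzaldehyde F6, and Tsuji–Wilkinson decarbonylation with stoichiometric RhCl(PPh3)3 in refluxing toluene would remove the formyl group and return bromide 6.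

Step 6. The global deprotection may lose selectivity: further demethylation at the 8-O or 3'-O methyl ether on warming, or Friedel–Crafts benzylation of the nucleophilic ring A position C6 if cation trapping is incomplete. The fallback sets out from 9 and comes back at 10, separating the two deprotections into orthogonal operations. Hydrogenolysis (H2, 1 atm, Pd/C, EtOAc–MeOH, rt) should give 4'-hydroxy-5,7,8,2',3'-pentamethoxyflavone F7 without any cationic benzyl species. AlCl3 in MeCN (rt to 50 °C), which cleaves only the methyl ether chelated to the C4 carbonyl, would then give 10.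

**Further compounds**
F1 | step 4 | (4-benzyloxy-2,3-dimethoxyphenyl)lithium | [Li]c1ccc(OCc2ccccc2)c(OC)c1OC
F2 | step 4 | 4-benzyloxy-2,3-dimethoxybenzoic acid | OC(=O)c1ccc(OCc2ccccc2)c(OC)c1OC
F3 | step 4 | 2-acetyl-3,5,6-trimethoxyphenyl 4-benzyloxy-2,3-dimethoxybenzoate | CC(=O)c1c(OC)cc(OC)c(OC)c1OC(=O)c1ccc(OCc2ccccc2)c(OC)c1OC
F4 | step 2 | 2-hydroxy-3,4-dimethoxybenzaldehyde | O=Cc1ccc(OC)c(OC)c1O
F5 | step 2 | 5-bromo-2-hydroxy-3,4-dimethoxybenzaldehyde | O=Cc1cc(Br)c(OC)c(OC)c1O
F6 | step 2 | 2-benzyloxy-5-bromo-3,4-dimethoxybenzaldehyde | O=Cc1cc(Br)c(OC)c(OC)c1OCc1ccccc1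
F7 | step 6 | 4'-hydroxy-5,7,8,2',3'-pentamethoxyflavone | COc1cc(OC)c2c(=O)cc(-c3ccc(O)c(OC)c3OC)oc2c1OC
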